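**Plan**

1. Retrosynthesis: the pyran ring (ring C) of the terminal unit (unit 4) is opened at C4–C4a (epoxide plus arene), then at the aryl ether bond O1–C2. The interflavan bonds C4(unit 2)–C8(unit 3), C4(unit 3)–C6(unit 4 arene) and C4(unit 1)–C6(unit 2) are cut next, leaving (−)-epicatechin three times, 3,5-bis(benzyloxy)phenol and a C6–C3 epoxy alcohol.
2. Forward: rings C of units 1 to 3 come ready-made from (−)-epicatechin. Units 1 and 2 are joined 4β→6 (bromine blocks C8), unit 3 is arylated at C4 with the silyl-masked phenol, the two halves are joined 4β→8, the phenol is unmasked and etherified, and ring C of unit 4 is closed last.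
3. Enabling feature: in ring A of unit 4 the oxygen O1 (on C8a) is para to the interflavan carbon C6. While ring C is open, C4a and C8 are equivalent ortho carbons (local twofold axis through C8a and C6), so closure at either gives only the 4→6 isomer; the open, silyl-shielded ring also does not compete as a nucleophile during chain assembly.
4. Stereochemistry: C2/C3 of units 1 to 3 come from (−)-epicatechin; every C4 is set 4β by attack on the C4 cation anti to the 2-aryl and 3-OH groups; C3 of unit 4 comes from a Sharpless kinetic-resolution epoxidation and C2 of unit 4 from Mitsunobu inversion.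

Key step: step 14

Remark: the target is read as epicatechin-(4β→6)-epicatechin-(4β→8)-epicatechin-(4β→6)-epicatechin (all 2R,3R, all 3,4-trans); units are numbered 1 (top) to 4 (terminal), rings are lettered A (benzo), B (catechol) and C (pyran), and the four 3-hydroxyl groups are carried unprotected.

**Route**

Step 1
Reactants: 1 (−)-epicatechin; 2 benzyl bromide
Product: 3 5,7,3',4'-tetra-O-benzyl-(−)-epicatechin
Conditions: BnBr (4.4 equiv), K2CO3, DMF, 0 °C → rt, N2
Reagents that add atoms: benzyl bromide, BrCc1ccccc1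
Why: Williamson O-benzylation in which carbonate deprotonates only the four phenols, so the secondary 3-OH and the C2/C3 stereocentres should stay untouched.

Step 2
Reactants: 3 5,7,3',4'-tetra-O-benzyl-(−)-epicatechin; 4 N-bromosuccinimide
Product: 5 8-bromo-5,7,3',4'-tetra-O-benzyl-(−)-epicatechin
Conditions: NBS (1.0 equiv), CH2Cl2, −40 → 0 °C
Reagents that add atoms: N-bromosuccinimide, BrN1C(=O)CCC1=O
Why: Electrophilic aromatic bromination at C8, the most nucleophilic carbon of ring A (between O1 and 7-OBn), should install the blocking group that forces later substitution to C6 and is removed in step 15.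

Step 3
Reactants: 5 8-bromo-5,7,3',4'-tetra-O-benzyl-(−)-epicatechin; 6 2-ethoxyethanol
Product: 7 8-bromo-5,7,3',4'-tetra-O-benzyl-4β-(2-ethoxyethoxy)-(−)-epicatechin (3,4-trans)
Conditions: DDQ (2 equiv), 2-ethoxyethanol (5 equiv), CH2Cl2, rt
Reagents that add atoms: 2-ethoxyethanol, CCOCCO
Why: Oxidative C4 alkoxylation: DDQ abstracts hydride from benzylic C4 (para/ortho to the ring-A oxygens) and the alcohol traps the cation anti to the 2-aryl and 3-OH groups, giving the 4β ether.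

Step 4
Reactants: 7 8-bromo-4β-(2-ethoxyethoxy) monomer; 8 benzyl mercaptan
Product: 9 8-bromo-5,7,3',4'-tetra-O-benzyl-4β-(benzylsulfanyl)-(−)-epicatechin (3,4-trans)
Conditions: BnSH (3 equiv), BF3·OEt2 (1.2 equiv), CH2Cl2, −78 → −40 °C
Reagents that add atoms: benzyl mercaptan, SCc1ccccc1
Why: Lewis-acid ionisation of the C4 ether and capture of the cation by the thiol from the β-face (thiolysis type) should give a 4β thioether that is inert to BF3·OEt2 at low temperature but labile to thiophilic silver.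

Step 5
Reactants: 7 8-bromo-4β-(2-ethoxyethoxy) monomer; 9 8-bromo-4β-(benzylsulfanyl) monomer
Product: 10 [8-bromo-5,7,3',4'-tetra-O-benzyl-epicatechin]-(4β→6)-[8-bromo-5,7,3',4'-tetra-O-benzyl-4β-(benzylsulfanyl)-epicatechin]
Conditions: 9 (3 equiv), BF3·OEt2 (1.5 equiv), 4 Å MS, CH2Cl2, −40 → −10 °C
Reagents that add atoms: none
Why: Friedel–Crafts-type interflavan coupling in which BF3 ionises only the C4–O bond of 7; with C8 brominated in both partners the cation can be taken only by C6 of 9, from the β-face, giving the 4β→6 bond with the thioether kept.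

Step 6
Reactants: 3 5,7,3',4'-tetra-O-benzyl-(−)-epicatechin; 6 2-ethoxyethanol
Product: 11 5,7,3',4'-tetra-O-benzyl-4β-(2-ethoxyethoxy)-(−)-epicatechin (3,4-trans)
Conditions: DDQ (2 equiv), 2-ethoxyethanol (5 equiv), CH2Cl2, rt
Reagents that add atoms: 2-ethoxyethanol, CCOCCO
Why: The same DDQ-mediated oxidative C4 alkoxylation as in step 3, with trapping of the C4 cation anti to the 2-aryl and 3-OH groups.

Step 7
Reactants: 12 3,5-bis(benzyloxy)phenol; 13 chlorotriisopropylsilane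
Product: 14 [3,5-bis(benzyloxy)phenoxy]triisopropylsilane
Conditions: iPr3SiCl, imidazole, DMF, rt
Reagents that add atoms: chlorotriisopropylsilane, CC(C)[Si](Cl)(C(C)C)C(C)C
Why: Phenol silylation gives a fluoride-labile mask whose bulk shields both carbons ortho to the silyloxy group.

Step 8
Reactants: 11 4β-(2-ethoxyethoxy) monomer; 14 silyl ether of 3,5-bis(benzyloxy)phenol
Product: 15 5,7,3',4'-tetra-O-benzyl-4β-[2,6-bis(benzyloxy)-4-(triisopropylsilyloxy)phenyl]-(−)-epicatechin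
Conditions: 14 (5 equiv), BF3·OEt2 (1.0 equiv), CH2Cl2, −78 → −30 °C
Reagents that add atoms: none
Why: Friedel–Crafts arylation of the C4 cation by excess 14 at the carbon para to the silyloxy group (the ortho carbons are shielded, as in β-selective substitution of N-triisopropylsilylpyrrole), from the β-face anti to the 2-aryl and 3-OH groups.

Step 9
Reactants: 10 dimer thioether; 15 C4-arylated unit 3
Product: 16 [8-bromo-tetra-O-benzyl-epicatechin]-(4β→6)-[8-bromo-tetra-O-benzyl-epicatechin]-(4β→8)-[tetra-O-benzyl-epicatechin] bearing at C4β of unit 3 a 2,6-bis(benzyloxy)-4-(triisopropylsilyloxy)phenyl group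
Conditions: 15 (1.5 equiv), AgBF4 (2 equiv), 2,6-di-tert-butyl-4-methylpyridine (2.5 equiv), 4 Å MS, THF/CH2Cl2, −20 → 0 °C, dark
Reagents that add atoms: none
Why: Thiophilic silver removes benzylthiolate from C4 of unit 2 and the cation is taken by C8 of unit 3 (the most nucleophilic free carbon; the silyl-flanked arene and the bromo rings are poor nucleophiles) from the β-face, giving the 4β→8 bond while the base buffers HBF4.

Step 10
Reactants: 16 silyl-masked trimer arene
Product: 17 the corresponding phenol: trimer bearing at C4β of unit 3 a 2,6-bis(benzyloxy)-4-hydroxyphenyl group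
Conditions: Bu4NF (1.2 equiv), AcOH (1.2 equiv), THF, 0 °C
Reagents that add atoms: none
Why: Fluoride cleavage of the aryl silyl ether should free the single phenol of the molecule, which sits para to the interflavan carbon.

Step 11
Reactants: 18 3,4-bis(benzyloxy)benzaldehyde; 19 vinylmagnesium bromide
Product: 20 rac-1-[3,4-bis(benzyloxy)phenyl]prop-2-en-1-ol
Conditions: CH2=CHMgBr, THF, −78 → 0 °C; aq. NH4Cl
Reagents that add atoms: vinylmagnesium bromide, C=C[Mg]Br
Why: Grignard 1,2-addition to the aldehyde gives the racemic aryl vinyl carbinol.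

Step 12
Reactants: 20 rac-1-[3,4-bis(benzyloxy)phenyl]prop-2-en-1-ol; 21 tert-butyl hydroperoxide
Product: 22 (S)-[3,4-bis(benzyloxy)phenyl][(2R)-oxiran-2-yl]methanol (erythro)
Conditions: Ti(OiPr)4 (0.1 equiv), L-(+)-diisopropyl tartrate (0.15 equiv), t-BuOOH (0.55 equiv), 4 Å MS, CH2Cl2, −20 °C
Reagents that add atoms: tert-butyl hydroperoxide, CC(C)(C)OO
Why: Sharpless kinetic-resolution epoxidation: with the L-(+)-tartrate the (R)-allylic alcohol should be epoxidised much faster than the (S)-enantiomer, which stays behind, and gives the erythro epoxy alcohol whose oxirane carbon becomes C3 of unit 4.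

Step 13
Reactants: 17 trimer phenol; 22 erythro epoxy alcohol
Product: 23 trimer bearing at C4β of unit 3 a 2,6-bis(benzyloxy)-4-{(R)-[3,4-bis(benzyloxy)phenyl][(2R)-oxiran-2-yl]methoxy}phenyl group
Conditions: 22 (1.5 equiv), PPh3, DIAD, THF, 0 °C → rt
Reagents that add atoms: none
Why: Mitsunobu etherification of the only phenol with the secondary benzylic alcohol should proceed with SN2 inversion to set the future C2 as R, while the hindered axial 3-OH groups cannot be displaced and the epoxide survives the neutral conditions.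

Step 14
Reactants: 23 aryl ether epoxide
Product: 24 8,8'-dibromo-hexadeca-O-benzyl tetramer: [8-bromo-5,7,3',4'-tetra-O-benzyl-epicatechin]-(4β→6)-[8-bromo-5,7,3',4'-tetra-O-benzyl-epicatechin]-(4β→8)-[5,7,3',4'-tetra-O-benzyl-epicatechin]-(4β→6)-[5,7,3',4'-tetra-O-benzyl-epicatechin]
Conditions: AuCl3 (10 mol %), AgOSO2CF3 (30 mol %), CH2Cl2 (0.002 M), −20 °C → rt
Reagents that add atoms: none
Why: Cationic trivalent gold binds the epoxide oxygen, the ring-A carbon ortho to the ether oxygen and para to a benzyloxy group attacks the terminal epoxide carbon (future C4) with C4–O cleavage, and loss of the arenium proton forms the C4–C4a bond and releases the 3-OH. The closest known reaction type is the gold- or Lewis-acid-catalysed intramolecular Friedel–Crafts cycloalkylation of aryl glycidyl ethers to chroman-3-ols. Ring C of unit 4 closes in the 6-endo-tet mode; 5-exo attack at C3 is disfavoured because C3 is secondary and inductively deactivated by the neighbouring C2–O bond. No new stereocentre is made: C3 keeps the epoxide C–O bond set by the tartrate in step 12 and C2 keeps the configuration set by the inversion in step 13, which together fix the 2,3-cis (2R,3R) arrangement. The step needs 4→6 and not 4→8 connectivity, secured because the ether oxygen (future O1) is para to the interflavan carbon (future C6), so the two ortho carbons are equivalent and either closure gives the same product. It must also outrun reaction at the free C6/C8 positions of units 1 to 3 and ionisation of the interflavan and benzylic C2–O bonds, which is secured by intramolecularity at high dilution, the bromine atoms on units 1 and 2 and a mild catalytic acid at low temperature.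

Step 15
Reactants: 24 protected dibromo tetramer
Product: 25 epicatechin-(4β→6)-epicatechin-(4β→8)-epicatechin-(4β→6)-epicatechin (CNP0120618.1)
Conditions: H2 (1 atm), Pd(OH)2/C, Et3N (2.2 equiv), THF/MeOH/H2O, rt
Reagents that add atoms: none
Why: Hydrogenolysis should cleave the sixteen benzyl ethers and reduce both aryl bromides (Et3N takes up HBr), while the flavan C2–O1 and C4–aryl bonds are known to survive these conditions.

**Compound list**

1 | (−)-epicatechin | Oc1cc(O)c2c(c1)O[C@H](c1ccc(O)c(O)c1)[C@H](O)C2 | starting material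
2 | benzyl bromide | BrCc1ccccc1 | starting material
3 | 5,7,3',4'-tetra-O-benzyl-(−)-epicatechin | c4ccccc4COc1cc(OCc4ccccc4)c2c(c1)O[C@H](c1ccc(OCc4ccccc4)c(OCc4ccccc4)c1)[C@H](O)C2 | intermediate
4 | N-bromosuccinimide | BrN1C(=O)CCC1=O | starting material
5 | 8-bromo-5,7,3',4'-tetra-O-benzyl-(−)-epicatechin | c4ccccc4COc1cc(OCc4ccccc4)c2c(c1Br)O[C@H](c1ccc(OCc4ccccc4)c(OCc4ccccc4)c1)[C@H](O)C2 | intermediate
6 | 2-ethoxyethanol | CCOCCO | starting material
7 | 8-bromo-5,7,3',4'-tetra-O-benzyl-4β-(2-ethoxyethoxy)-(−)-epicatechin | c4ccccc4COc1cc(OCc4ccccc4)c2c(c1Br)O[C@H](c1ccc(OCc4ccccc4)c(OCc4ccccc4)c1)[C@H](O)[C@H]2OCCOCC | intermediate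
8 | benzyl mercaptan | SCc1ccccc1 | starting material
9 | 8-bromo-5,7,3',4'-tetra-O-benzyl-4β-(benzylsulfanyl)-(−)-epicatechin | c4ccccc4COc1cc(OCc4ccccc4)c2c(c1Br)O[C@H](c1ccc(OCc4ccccc4)c(OCc4ccccc4)c1)[C@H](O)[C@H]2SCc4ccccc4 | intermediate
10 | [8-bromo-tetra-O-benzyl-epicatechin]-(4β→6)-[8-bromo-tetra-O-benzyl-4β-(benzylsulfanyl)-epicatechin] | c4ccccc4COc1cc(OCc4ccccc4)c2c(c1Br)O[C@H](c1ccc(OCc4ccccc4)c(OCc4ccccc4)c1)[C@H](O)[C@H]2c1c(OCc4ccccc4)c(Br)c2c(c1OCc4ccccc4)[C@H](SCc4ccccc4)[C@@H](O)[C@@H](c1ccc(OCc4ccccc4)c(OCc4ccccc4)c1)O2 | intermediate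
11 | 5,7,3',4'-tetra-O-benzyl-4β-(2-ethoxyethoxy)-(−)-epicatechin | c4ccccc4COc1cc(OCc4ccccc4)c2c(c1)O[C@H](c1ccc(OCc4ccccc4)c(OCc4ccccc4)c1)[C@H](O)[C@H]2OCCOCC | intermediate
12 | 3,5-bis(benzyloxy)phenol | Oc1cc(OCc2ccccc2)cc(OCc2ccccc2)c1 | starting material
13 | chlorotriisopropylsilane | CC(C)[Si](Cl)(C(C)C)C(C)C | starting material
14 | [3,5-bis(benzyloxy)phenoxy]triisopropylsilane | CC(C)[Si](Oc1cc(OCc2ccccc2)cc(OCc2ccccc2)c1)(C(C)C)C(C)C | intermediate
15 | 5,7,3',4'-tetra-O-benzyl-4β-[2,6-bis(benzyloxy)-4-(triisopropylsilyloxy)phenyl]-(−)-epicatechin | c4ccccc4COc1cc(OCc4ccccc4)c2c(c1)O[C@H](c1ccc(OCc4ccccc4)c(OCc4ccccc4)c1)[C@H](O)[C@H]2c1c(OCc4ccccc4)cc(O[Si](C(C)C)(C(C)C)C(C)C)cc1OCc4ccccc4 | intermediate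
16 | benzylated trimer (8-bromo in units 1 and 2; 4β→6, 4β→8) with 2,6-bis(benzyloxy)-4-(triisopropylsilyloxy)phenyl at C4β of unit 3 | c4ccccc4COc1cc(OCc4ccccc4)c2c(c1Br)O[C@H](c1ccc(OCc4ccccc4)c(OCc4ccccc4)c1)[C@H](O)[C@H]2c1c(OCc4ccccc4)c(Br)c2c(c1OCc4ccccc4)[C@H](c1c(OCc4ccccc4)cc(OCc4ccccc4)c3c1O[C@H](c1ccc(OCc4ccccc4)c(OCc4ccccc4)c1)[C@H](O)[C@H]3c1c(OCc4ccccc4)cc(O[Si](C(C)C)(C(C)C)C(C)C)cc1OCc4ccccc4)[C@@H](O)[C@@H](c1ccc(OCc4ccccc4)c(OCc4ccccc4)c1)O2 | intermediate
17 | benzylated trimer with 2,6-bis(benzyloxy)-4-hydroxyphenyl at C4β of unit 3 | c4ccccc4COc1cc(OCc4ccccc4)c2c(c1Br)O[C@H](c1ccc(OCc4ccccc4)c(OCc4ccccc4)c1)[C@H](O)[C@H]2c1c(OCc4ccccc4)c(Br)c2c(c1OCc4ccccc4)[C@H](c1c(OCc4ccccc4)cc(OCc4ccccc4)c3c1O[C@H](c1ccc(OCc4ccccc4)c(OCc4ccccc4)c1)[C@H](O)[C@H]3c1c(OCc4ccccc4)cc(O)cc1OCc4ccccc4)[C@@H](O)[C@@H](c1ccc(OCc4ccccc4)c(OCc4ccccc4)c1)O2 | intermediate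
18 | 3,4-bis(benzyloxy)benzaldehyde | O=Cc1ccc(OCc2ccccc2)c(OCc2ccccc2)c1 | starting material
19 | vinylmagnesium bromide | C=C[Mg]Br | starting material
20 | rac-1-[3,4-bis(benzyloxy)phenyl]prop-2-en-1-ol | C=CC(O)c1ccc(OCc2ccccc2)c(OCc2ccccc2)c1 | intermediate
21 | tert-butyl hydroperoxide | CC(C)(C)OO | starting material
22 | (S)-[3,4-bis(benzyloxy)phenyl][(2R)-oxiran-2-yl]methanol | C1[C@@H](O1)[C@H](c1ccc(OCc2ccccc2)c(OCc2ccccc2)c1)O | intermediate
23 | benzylated trimer with 2,6-bis(benzyloxy)-4-{(R)-[3,4-bis(benzyloxy)phenyl][(2R)-oxiran-2-yl]methoxy}phenyl at C4β of unit 3 | c4ccccc4COc1cc(OCc4ccccc4)c2c(c1Br)O[C@H](c1ccc(OCc4ccccc4)c(OCc4ccccc4)c1)[C@H](O)[C@H]2c1c(OCc4ccccc4)c(Br)c2c(c1OCc4ccccc4)[C@H](c1c(OCc4ccccc4)cc(OCc4ccccc4)c3c1O[C@H](c1ccc(OCc4ccccc4)c(OCc4ccccc4)c1)[C@H](O)[C@H]3c1c(OCc4ccccc4)cc(O[C@H](c6ccc(OCc4ccccc4)c(OCc4ccccc4)c6)[C@H]5CO5)cc1OCc4ccccc4)[C@@H](O)[C@@H](c1ccc(OCc4ccccc4)c(OCc4ccccc4)c1)O2 | intermediate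
24 | 8,8'-dibromo-hexadeca-O-benzyl epicatechin-(4β→6)-epicatechin-(4β→8)-epicatechin-(4β→6)-epicatechin (bromine at C8 of units 1 and 2; four free 3-OH) | c4ccccc4COc1cc(OCc4ccccc4)c2c(c1Br)O[C@H](c1ccc(OCc4ccccc4)c(OCc4ccccc4)c1)[C@H](O)[C@H]2c1c(OCc4ccccc4)c(Br)c2c(c1OCc4ccccc4)[C@H](c1c(OCc4ccccc4)cc(OCc4ccccc4)c3c1O[C@H](c1ccc(OCc4ccccc4)c(OCc4ccccc4)c1)[C@H](O)[C@H]3c1c(OCc4ccccc4)cc3c(c1OCc4ccccc4)C[C@@H](O)[C@@H](c1ccc(OCc4ccccc4)c(OCc4ccccc4)c1)O3)[C@@H](O)[C@@H](c1ccc(OCc4ccccc4)c(OCc4ccccc4)c1)O2 | intermediate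
25 | epicatechin-(4β→6)-epicatechin-(4β→8)-epicatechin-(4β→6)-epicatechin (CNP0120618.1) | Oc1cc(O)c2c(c1)O[C@H](c1ccc(O)c(O)c1)[C@H](O)[C@H]2c1c(O)cc2c(c1O)[C@H](c1c(O)cc(O)c3c1O[C@H](c1ccc(O)c(O)c1)[C@H](O)[C@H]3c1c(O)cc3c(c1O)C[C@@H](O)[C@@H](c1ccc(O)c(O)c1)O3)[C@@H](O)[C@@H](c1ccc(O)c(O)c1)O2 | target

**Count and risks**

Total step count: 15. Longest linear sequence: 10 steps (steps 1, 2, 3, 4, 5, 9, 10, 13, 14, 15, from (−)-epicatechin).

Steps most likely to fail:

Step 5. The brominated, hindered C6 of 9 may attack too slowly, so that the cation from 7 condenses with itself or the thioether is eroded on long exposure to BF3. Fallback, setting out from 5 and 7: 7 is coupled with an excess of the simpler nucleophile 5 (BF3·OEt2, CH2Cl2) to give [8-bromo-tetra-O-benzyl-epicatechin]-(4β→6)-[8-bromo-tetra-O-benzyl-epicatechin] F1. Its only C4 methylene (unit 2) is then oxidised with DDQ and 2-ethoxyethanol (6) to the dimer carrying a 4β-(2-ethoxyethoxy) group on unit 2 F2. F2 is coupled with 15 under BF3·OEt2 in place of the silver activation, and the route is rejoined at 16.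

Step 14. The benzylic C2–O aryl ether bond may ionise under the Lewis acid (loss of C2 configuration or cleavage back to the phenol), the epoxide may open in the 5-exo sense, or interflavan bonds may scramble. Fallback with reversed polarity, setting out from 17: iodination with N-iodosuccinimide (CH2Cl2, −40 °C) ortho to the free hydroxyl gives the trimer ortho-iodophenol F3. Mitsunobu etherification with 22 (PPh3, DIAD) gives the trimer iodoaryl epoxy ether F4. Iodine–magnesium exchange with excess iPrMgCl·LiCl (−40 °C, selective over the two aryl bromides, the excess taking up the three OH protons) and warming with catalytic CuI lets the aryl metal open the epoxide at its terminal carbon, and the route is rejoined at 24.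

Step 8. Site selectivity between the carbon para and the carbons ortho to the silyloxy group may be poor, giving an isomeric adduct that would later lead to 4→8 connectivity. Fallback, setting out from 11: coupling with excess phloroglucinol (benzene-1,3,5-triol; BF3·OEt2, THF/CH2Cl2), which has no regiochemical choice, gives 5,7,3',4'-tetra-O-benzyl-4β-(2,4,6-trihydroxyphenyl)-epicatechin F5. Silylation with 13 and imidazole at −20 °C takes the one unhindered hydroxyl (para to the flavanyl group) to give 5,7,3',4'-tetra-O-benzyl-4β-[2,6-dihydroxy-4-(triisopropylsilyloxy)phenyl]-epicatechin F6. Benzylation of the two remaining phenols with 2 and K2CO3 in DMF rejoins the route at 15.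

**Further compounds**

F1 | step 5 | [8-bromo-tetra-O-benzyl-epicatechin]-(4β→6)-[8-bromo-tetra-O-benzyl-epicatechin] | c4ccccc4COc1cc(OCc4ccccc4)c2c(c1Br)O[C@H](c1ccc(OCc4ccccc4)c(OCc4ccccc4)c1)[C@H](O)[C@H]2c1c(OCc4ccccc4)c(Br)c2c(c1OCc4ccccc4)C[C@@H](O)[C@@H](c1ccc(OCc4ccccc4)c(OCc4ccccc4)c1)O2
F2 | step 5 | [8-bromo-tetra-O-benzyl-epicatechin]-(4β→6)-[8-bromo-tetra-O-benzyl-4β-(2-ethoxyethoxy)-epicatechin] | c4ccccc4COc1cc(OCc4ccccc4)c2c(c1Br)O[C@H](c1ccc(OCc4ccccc4)c(OCc4ccccc4)c1)[C@H](O)[C@H]2c1c(OCc4ccccc4)c(Br)c2c(c1OCc4ccccc4)[C@H](OCCOCC)[C@@H](O)[C@@H](c1ccc(OCc4ccccc4)c(OCc4ccccc4)c1)O2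
F3 | step 14 | benzylated trimer with 2,6-bis(benzyloxy)-4-hydroxy-3-iodophenyl at C4β of unit 3 | c4ccccc4COc1cc(OCc4ccccc4)c2c(c1Br)O[C@H](c1ccc(OCc4ccccc4)c(OCc4ccccc4)c1)[C@H](O)[C@H]2c1c(OCc4ccccc4)c(Br)c2c(c1OCc4ccccc4)[C@H](c1c(OCc4ccccc4)cc(OCc4ccccc4)c3c1O[C@H](c1ccc(OCc4ccccc4)c(OCc4ccccc4)c1)[C@H](O)[C@H]3c1c(OCc4ccccc4)c(I)c(O)cc1OCc4ccccc4)[C@@H](O)[C@@H](c1ccc(OCc4ccccc4)c(OCc4ccccc4)c1)O2
F4 | step 14 | benzylated trimer with 2,6-bis(benzyloxy)-3-iodo-4-{(R)-[3,4-bis(benzyloxy)phenyl][(2R)-oxiran-2-yl]methoxy}phenyl at C4β of unit 3 | c4ccccc4COc1cc(OCc4ccccc4)c2c(c1Br)O[C@H](c1ccc(OCc4ccccc4)c(OCc4ccccc4)c1)[C@H](O)[C@H]2c1c(OCc4ccccc4)c(Br)c2c(c1OCc4ccccc4)[C@H](c1c(OCc4ccccc4)cc(OCc4ccccc4)c3c1O[C@H](c1ccc(OCc4ccccc4)c(OCc4ccccc4)c1)[C@H](O)[C@H]3c1c(OCc4ccccc4)c(I)c(O[C@H](c6ccc(OCc4ccccc4)c(OCc4ccccc4)c6)[C@H]5CO5)cc1OCc4ccccc4)[C@@H](O)[C@@H](c1ccc(OCc4ccccc4)c(OCc4ccccc4)c1)O2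
F5 | step 8 | 5,7,3',4'-tetra-O-benzyl-4β-(2,4,6-trihydroxyphenyl)-epicatechin | c4ccccc4COc1cc(OCc4ccccc4)c2c(c1)O[C@H](c1ccc(OCc4ccccc4)c(OCc4ccccc4)c1)[C@H](O)[C@H]2c1c(O)cc(O)cc1O
F6 | step 8 | 5,7,3',4'-tetra-O-benzyl-4β-[2,6-dihydroxy-4-(triisopropylsilyloxy)phenyl]-epicatechin | c4ccccc4COc1cc(OCc4ccccc4)c2c(c1)O[C@H](c1ccc(OCc4ccccc4)c(OCc4ccccc4)c1)[C@H](O)[C@H]2c1c(O)cc(O[Si](C(C)C)(C(C)C)C(C)C)cc1O
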